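**Plan**
Numbering (germacranolide): C1=C10 enoate with ester carbon C14; oxirane C4–C5; lactone O–C6–C7–C11(=C13)–C12; methacrylate on C8; acetate on C9.
Retrosynthesis cuts, in order: C8–O(methacryloyl), made with inversion; ring bond C7–C8 of the ten-membered carbocycle; C7=C11 of a butenolide (metathesis) and its ester C–O; C10–C14 (carbonylation); C9–C10 (acetylide acylation); C6–C7 (vinyl addition); back to nerol.
Enabling feature: C8 bears oxygen and is bonded to C7, the β-carbon of the α-methylene-γ-butyrolactone, so C13=C11–C7–C8–O is a homoallylic alcohol. It is the retron of a 2-(alkoxycarbonyl)allyl metal, generated on C13 of a preformed 3-(bromomethyl)butenolide, adding through C7 to a C8 aldehyde.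
Forward ring order: oxirane (step 1), butenolide (step 15), ten-membered carbocycle last (step 18, C7–C8), which also moves the double bond to C11=C13; the chain C6→C1→C10→C9→C8 is grown linearly from nerol.
Stereochemistry: C4/C5 from Sharpless epoxidation of the Z-allylic alcohol; C6 by Felkin–Anh addition to the epoxy aldehyde; C9 by Noyori transfer hydrogenation; C1=C10 geometry by syn-hydrostannation; C7 and C8 in the ring closure (C8 formed as 8R), C8 then inverted in the Mitsunobu esterification.

Key step: step 18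

Remark: the target is read as 4R,5S,6S,7R,8S,9S with a ring-cis (CIP E) C1=C10 bond, a cis-oxirane (C3 and C6 on the same side) and a trans-fused lactone. The cis-oxirane is why nerol, not geraniol, is the starting material.

Step 1
Reactants: 1 nerol
Product: 2 (2S,3R)-2,3-epoxynerol
Conditions: t-BuOOH, Ti(OiPr)4 (cat.), L-(+)-diethyl tartrate (cat.), 4 Å molecular sieves, CH2Cl2, −20 °C
Reagents that add atoms: tert-butyl hydroperoxide, CC(C)(C)OO
Why: Sharpless asymmetric epoxidation of the primary allylic alcohol; the L-(+)-tartrate titanium complex selects one olefin face and sets C4 (R) and C5 (S), the cis-oxirane geometry comes from the Z olefin, and the remote trisubstituted olefin, having no directing hydroxyl, is left alone.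

Step 2
Reactants: 2 (2S,3R)-2,3-epoxynerol
Product: 3 (2R,3R)-2,3-epoxyneral
Conditions: TEMPO (cat.), PhI(OAc)2, CH2Cl2, rt
Reagents that add atoms: none
Why: TEMPO-catalysed oxidation of the primary alcohol should stop at the aldehyde and leave oxirane and olefin untouched (the descriptor at C5 changes only through CIP priority).

Step 3
Reactants: 3 (2R,3R)-2,3-epoxyneral
Product: 4 (6S)-allylic alcohol (vinyl carbinol next to the oxirane)
Conditions: CH2=CHMgBr, THF, −78 °C
Reagents that add atoms: vinylmagnesium bromide, C=C[Mg]Br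
Why: Felkin–Anh addition of the Grignard reagent to the α,β-epoxy aldehyde; attack anti to the oxirane C5–O bond and past the small C5–H should set C6 (S), anti to the oxirane oxygen, helped by the cis substituent on the oxirane.

Step 4
Reactants: 4 (6S)-allylic alcohol
Product: 5 silyl ether of 4
Conditions: TBSCl, imidazole, DMF, rt
Reagents that add atoms: tert-butyldimethylsilyl chloride, CC(C)(C)[Si](C)(C)Cl
Why: Standard silylation protects the C6 hydroxyl for the basic and organometallic steps that follow.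

Step 5
Reactants: 5 silyl ether
Product: 7 C1 aldehyde, via ozonide 6 (not isolated)
Conditions: O3, CH2Cl2, −78 °C (Sudan Red 7B end point); then Me2S, −78 °C to rt
Reagents that add atoms: ozone, [O-][O+]=O
Why: Ozonolysis with reductive work-up; the electron-rich trisubstituted olefin should react well before the monosubstituted olefin deactivated by the allylic silyloxy group, and the indicator marks the end point.

Step 6
Reactants: 7 C1 aldehyde
Product: 8 terminal alkyne (C1≡C10)
Conditions: dimethyl (1-diazo-2-oxopropyl)phosphonate, K2CO3, MeOH, 0 °C to rt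
Reagents that add atoms: dimethyl (1-diazo-2-oxopropyl)phosphonate, CC(=O)C(=[N+]=[N-])P(=O)(OC)OC
Why: Seyferth–Gilbert homologation in the Ohira–Bestmann form adds C10 under mild carbonate conditions compatible with the oxirane and the silyl ether.

Step 7
Reactants: 9 4-methoxybenzyl alcohol; 10 2-chloro-N-methoxy-N-methylacetamide
Product: 11 N-methoxy-2-[(4-methoxybenzyl)oxy]-N-methylacetamide
Conditions: NaH, Bu4NI (cat.), THF, 0 °C to rt
Reagents that add atoms: none
Why: Williamson ether synthesis; SN2 displacement of the activated α-chloride by the alkoxide gives the C8–C9 building block with C8 already protected as a p-methoxybenzyl ether.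

Step 8
Reactants: 8 terminal alkyne; 11 N-methoxy-2-[(4-methoxybenzyl)oxy]-N-methylacetamide
Product: 13 ynone, via lithium acetylide 12 (not isolated)
Conditions: n-BuLi, THF, −78 °C; then 11, −78 to −20 °C
Reagents that add atoms: none
Why: Acylation of an acetylide by a Weinreb amide forms C9–C10; the chelated tetrahedral adduct prevents over-addition and the cold acetylide does not open the oxirane.

Step 9
Reactants: 13 ynone
Product: 14 (9S)-propargylic alcohol
Conditions: Ru(p-cymene)[(R,R)-TsNCH(Ph)CH(Ph)NH] (cat.), i-PrOH, rt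
Reagents that add atoms: none
Why: Noyori asymmetric transfer hydrogenation of an alkynyl ketone; the (R,R) catalyst distinguishes the alkynyl from the alkoxymethyl side and should set C9 (S), with oxirane, olefin and silyl ether inert.

Step 10
Reactants: 14 (9S)-propargylic alcohol
Product: 16 (E)-vinyl iodide, via vinylstannane 15 (not isolated)
Conditions: Bu3SnH, PdCl2(PPh3)2 (cat.), THF, 0 °C; then I2, CH2Cl2, 0 °C
Reagents that add atoms: iodine, II
Why: Palladium-catalysed syn-hydrostannation should place tin on C10 (the alkyne carbon next to the oxygenated C9) and hydrogen on C1, and iododestannylation with retention then fixes C2 and C9 cis on the double bond, the geometry of the target enoate.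

Step 11
Reactants: 16 (E)-vinyl iodide
Product: 17 hydroxy enoate (methyl ester on C10)
Conditions: CO (1 atm), Pd(OAc)2 (cat.), PPh3, Et3N, MeOH/DMF, 50 °C
Reagents that add atoms: carbon monoxide, [C-]#[O+]; methanol, CO
Why: Palladium-catalysed methoxycarbonylation (oxidative addition, CO insertion, methanolysis) replaces iodine by CO2Me with retention of geometry; the large excess of methanol should outrun capture by the neighbouring hydroxyl.

Step 12
Reactants: 17 hydroxy enoate
Product: 18 C9 acetate
Conditions: Ac2O, pyridine, DMAP (cat.), CH2Cl2, 0 °C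
Reagents that add atoms: acetic anhydride, CC(=O)OC(C)=O
Why: Acylation of the secondary allylic alcohol installs the C9 acetate of the target without touching the stereocentre.

Step 13
Reactants: 18 C9 acetate
Product: 19 C6 alcohol
Conditions: Bu4NF, AcOH, THF, 0 °C to rt
Reagents that add atoms: none
Why: Fluoride desilylation; acetic acid buffering should keep the freed C6 oxygen from Payne rearrangement onto the oxirane and from attacking the esters.

Step 14
Reactants: 19 C6 alcohol
Product: 20 2-(bromomethyl)acrylate ester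
Conditions: 2-(bromomethyl)acrylic acid, DIC, DMAP (cat.), CH2Cl2, 0 °C
Reagents that add atoms: 2-(bromomethyl)acrylic acid, C=C(CBr)C(=O)O
Why: Steglich esterification brings in C11, C12 and C13; low temperature and only catalytic DMAP should spare the allylic bromide.

Step 15
Reactants: 20 2-(bromomethyl)acrylate ester
Product: 21 3-(bromomethyl)butenolide
Conditions: second-generation Hoveyda–Grubbs catalyst RuCl2(=CH-C6H4-2-OiPr)(H2IMes) (cat.), toluene, 80 °C, 5 mM
Reagents that add atoms: none
Why: Ring-closing metathesis between the C7 vinyl group and the 1,1-disubstituted acrylate closes the butenolide (C7=C11) with loss of ethylene; the trisubstituted, electron-poor C1=C10 enoate should not take part, and a phosphine-free catalyst avoids quaternisation by the allylic bromide.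

Step 16
Reactants: 21 3-(bromomethyl)butenolide
Product: 22 C8 primary alcohol
Conditions: DDQ, CH2Cl2/pH 7 buffer, 0 °C
Reagents that add atoms: none
Why: Oxidative cleavage of the p-methoxybenzyl ether under neutral conditions should spare the allylic bromide, the oxirane and the acetate; the product is taken on at once to limit acetate migration and lactonisation onto the C14 ester.

Step 17
Reactants: 22 C8 primary alcohol
Product: 23 C8 aldehyde
Conditions: Dess–Martin periodinane, NaHCO3, CH2Cl2, 0 °C to rt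
Reagents that add atoms: none
Why: Buffered Dess–Martin oxidation should give the α-acetoxy aldehyde without epimerising C9; it is used crude.

Step 18
Reactants: 23 C8 aldehyde
Product: 25 macrocyclic 8R alcohol, via allylchromium dichloride 24 (not isolated)
Conditions: CrCl2 (excess), THF, rt, slow addition of 23 (final ca. 1 mM); aqueous work-up
Reagents that add atoms: none
Why: Intramolecular Nozaki–Hiyama–Kishi-type 2-(alkoxycarbonyl)allylation: two equivalents of divalent chromium reduce the C13–Br bond to allylchromium 24, whose γ-carbon C7 adds to the C8 aldehyde through a six-membered chair (Zimmerman–Traxler) transition state while the double bond moves from C7=C11 to C11=C13, so the exocyclic methylene of the lactone appears in the same event. The closest known reactions are the chromium-mediated addition of 3-(bromomethyl)furan-2(5H)-one to aldehydes and the chromium-mediated allylation macrocyclisations used for ten-membered germacrane rings. The carbocycle closes in a 10-exo-trig mode onto the aldehyde carbonyl, with the oxirane and lactone rings already in place and slow addition at high dilution keeping the reaction intramolecular. C7 is controlled by the C6 stereocentre of the butenolide: the aldehyde arm is expected to reach C7 on the face opposite to the C5 substituent, giving the trans-fused lactone (7R). C8 is controlled by the chair transition state: the ring-locked E geometry of the allyl unit (C6 trans to C13) and an equatorial C9 give the 7,8-anti alkoxide (8R), and Felkin–Anh induction from the C9 acetate points the same way; this 8R alcohol is what the inverting next step needs. The step needs γ- over α-attack (the ester-substituted allylchromium reacts through C7), addition to the aldehyde in preference to the three ester carbonyls, and survival of the oxirane, all of which are normal for CrCl2.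

Step 19
Reactants: 25 macrocyclic 8R alcohol
Product: 26 target compound
Conditions: methacrylic acid, PPh3, DIAD (betaine pre-formed), toluene, 0 °C to rt
Reagents that add atoms: methacrylic acid, C=C(C)C(=O)O
Why: Mitsunobu esterification; the C8 hydroxyl is activated on phosphorus and displaced by methacrylate with SN2 inversion, turning 8R into the 8S ester of the target, and pre-forming the betaine keeps free phosphine away from the α-methylene lactone and the allylic acetate.

**Compound list**
1 | nerol, (2Z)-3,7-dimethylocta-2,6-dien-1-ol | CC(C)=CCC/C(C)=C\CO | starting material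
2 | [(2S,3R)-3-methyl-3-(4-methylpent-3-en-1-yl)oxiran-2-yl]methanol | CC(C)=CCC[C@@]1(C)O[C@H]1CO | intermediate
3 | (2R,3R)-3-methyl-3-(4-methylpent-3-en-1-yl)oxirane-2-carbaldehyde | CC(C)=CCC[C@@]1(C)O[C@H]1C=O | intermediate
4 | (1S)-1-[(2S,3R)-3-methyl-3-(4-methylpent-3-en-1-yl)oxiran-2-yl]prop-2-en-1-ol | CC(C)=CCC[C@@]1(C)O[C@H]1[C@@H](O)C=C | intermediate
5 | tert-butyl({(1S)-1-[(2S,3R)-3-methyl-3-(4-methylpent-3-en-1-yl)oxiran-2-yl]prop-2-en-1-yl}oxy)dimethylsilane | CC(C)=CCC[C@@]1(C)O[C@H]1[C@@H](O[Si](C)(C)C(C)(C)C)C=C | intermediate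
6 | ozonide of 5 (3,3-dimethyl-1,2,4-trioxolane on the former trisubstituted olefin, mixture at the ring CH) | CC1(C)OOC(CC[C@@]2(C)O[C@H]2[C@@H](O[Si](C)(C)C(C)(C)C)C=C)O1 | intermediate (not isolated)
7 | 3-[(2R,3S)-3-{(1S)-1-[(tert-butyldimethylsilyl)oxy]prop-2-en-1-yl}-2-methyloxiran-2-yl]propanal | O=CCC[C@@]1(C)O[C@H]1[C@@H](O[Si](C)(C)C(C)(C)C)C=C | intermediate
8 | tert-butyl({(1S)-1-[(2S,3R)-3-(but-3-yn-1-yl)-3-methyloxiran-2-yl]prop-2-en-1-yl}oxy)dimethylsilane | C#CCC[C@@]1(C)O[C@H]1[C@@H](O[Si](C)(C)C(C)(C)C)C=C | intermediate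
9 | 4-methoxybenzyl alcohol | COc1ccc(CO)cc1 | starting material
10 | 2-chloro-N-methoxy-N-methylacetamide | CON(C)C(=O)CCl | starting material
11 | N-methoxy-2-[(4-methoxybenzyl)oxy]-N-methylacetamide | COc1ccc(COCC(=O)N(C)OC)cc1 | intermediate
12 | lithium acetylide of 8 | [Li]C#CCC[C@@]1(C)O[C@H]1[C@@H](O[Si](C)(C)C(C)(C)C)C=C | intermediate (not isolated)
13 | 6-[(2R,3S)-3-{(1S)-1-[(tert-butyldimethylsilyl)oxy]prop-2-en-1-yl}-2-methyloxiran-2-yl]-1-[(4-methoxybenzyl)oxy]hex-3-yn-2-one | COc1ccc(COCC(=O)C#CCC[C@@]2(C)O[C@H]2[C@@H](O[Si](C)(C)C(C)(C)C)C=C)cc1 | intermediate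
14 | (2S)-6-[(2R,3S)-3-{(1S)-1-[(tert-butyldimethylsilyl)oxy]prop-2-en-1-yl}-2-methyloxiran-2-yl]-1-[(4-methoxybenzyl)oxy]hex-3-yn-2-ol | COc1ccc(COC[C@@H](O)C#CCC[C@@]2(C)O[C@H]2[C@@H](O[Si](C)(C)C(C)(C)C)C=C)cc1 | intermediate
15 | (2R,3E)-6-[(2R,3S)-3-{(1S)-1-[(tert-butyldimethylsilyl)oxy]prop-2-en-1-yl}-2-methyloxiran-2-yl]-1-[(4-methoxybenzyl)oxy]-3-(tributylstannyl)hex-3-en-2-ol | COc1ccc(COC[C@@H](O)/C(=C\CC[C@@]2(C)O[C@H]2[C@@H](O[Si](C)(C)C(C)(C)C)C=C)[Sn](CCCC)(CCCC)CCCC)cc1 | intermediate (not isolated)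
16 | (2R,3E)-6-[(2R,3S)-3-{(1S)-1-[(tert-butyldimethylsilyl)oxy]prop-2-en-1-yl}-2-methyloxiran-2-yl]-3-iodo-1-[(4-methoxybenzyl)oxy]hex-3-en-2-ol | COc1ccc(COC[C@@H](O)/C(I)=C\CC[C@@]2(C)O[C@H]2[C@@H](O[Si](C)(C)C(C)(C)C)C=C)cc1 | intermediate
17 | methyl (2E)-5-[(2R,3S)-3-{(1S)-1-[(tert-butyldimethylsilyl)oxy]prop-2-en-1-yl}-2-methyloxiran-2-yl]-2-{(1S)-1-hydroxy-2-[(4-methoxybenzyl)oxy]ethyl}pent-2-enoate | COc1ccc(COC[C@@H](O)/C(C(=O)OC)=C\CC[C@@]2(C)O[C@H]2[C@@H](O[Si](C)(C)C(C)(C)C)C=C)cc1 | intermediate
18 | methyl (2E)-2-{(1S)-1-acetoxy-2-[(4-methoxybenzyl)oxy]ethyl}-5-[(2R,3S)-3-{(1S)-1-[(tert-butyldimethylsilyl)oxy]prop-2-en-1-yl}-2-methyloxiran-2-yl]pent-2-enoate | COc1ccc(COC[C@@H](OC(C)=O)/C(C(=O)OC)=C\CC[C@@]2(C)O[C@H]2[C@@H](O[Si](C)(C)C(C)(C)C)C=C)cc1 | intermediate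
19 | methyl (2E)-2-{(1S)-1-acetoxy-2-[(4-methoxybenzyl)oxy]ethyl}-5-{(2R,3S)-3-[(1S)-1-hydroxyprop-2-en-1-yl]-2-methyloxiran-2-yl}pent-2-enoate | COc1ccc(COC[C@@H](OC(C)=O)/C(C(=O)OC)=C\CC[C@@]2(C)O[C@H]2[C@@H](O)C=C)cc1 | intermediate
20 | methyl (2E)-2-{(1S)-1-acetoxy-2-[(4-methoxybenzyl)oxy]ethyl}-5-{(2R,3S)-3-[(1S)-1-{[2-(bromomethyl)prop-2-enoyl]oxy}prop-2-en-1-yl]-2-methyloxiran-2-yl}pent-2-enoate | COc1ccc(COC[C@@H](OC(C)=O)/C(C(=O)OC)=C\CC[C@@]2(C)O[C@H]2[C@@H](OC(=O)C(=C)CBr)C=C)cc1 | intermediate
21 | methyl (2E)-2-{(1S)-1-acetoxy-2-[(4-methoxybenzyl)oxy]ethyl}-5-{(2R,3S)-3-[(2S)-4-(bromomethyl)-5-oxo-2,5-dihydrofuran-2-yl]-2-methyloxiran-2-yl}pent-2-enoate | COc1ccc(COC[C@@H](OC(C)=O)/C(C(=O)OC)=C\CC[C@@]2(C)O[C@H]2[C@H]2OC(=O)C(CBr)=C2)cc1 | intermediate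
22 | methyl (2E)-2-[(1S)-1-acetoxy-2-hydroxyethyl]-5-{(2R,3S)-3-[(2S)-4-(bromomethyl)-5-oxo-2,5-dihydrofuran-2-yl]-2-methyloxiran-2-yl}pent-2-enoate | OC[C@@H](OC(C)=O)/C(C(=O)OC)=C\CC[C@@]1(C)O[C@H]1[C@H]1OC(=O)C(CBr)=C1 | intermediate
23 | methyl (2E)-2-[(1S)-1-acetoxy-2-oxoethyl]-5-{(2R,3S)-3-[(2S)-4-(bromomethyl)-5-oxo-2,5-dihydrofuran-2-yl]-2-methyloxiran-2-yl}pent-2-enoate | O=C[C@@H](OC(C)=O)/C(C(=O)OC)=C\CC[C@@]1(C)O[C@H]1[C@H]1OC(=O)C(CBr)=C1 | intermediate
24 | allylchromium dichloride derived from 23 (CrCl2 on the former CH2Br carbon C13) | O=C[C@@H](OC(C)=O)/C(C(=O)OC)=C\CC[C@@]1(C)O[C@H]1[C@H]1OC(=O)C(C[Cr](Cl)Cl)=C1 | intermediate (not isolated)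
25 | methyl (1S,2S,4R,7E,9S,10R,11R)-9-acetyloxy-10-hydroxy-4-methyl-12-methylidene-13-oxo-3,14-dioxatricyclo[9.3.0.0(2,4)]tetradec-7-ene-8-carboxylate (germacrane numbering: 4R,5S,6S,7R,8R,9S; the 8-epimeric free alcohol) | O[C@@H]1[C@H]2C(=C)C(=O)O[C@@H]2[C@@H]2O[C@]2(C)CC/C=C(/C(=O)OC)[C@@H]1OC(C)=O | intermediate
26 | methyl (1S,2S,4R,7E,9S,10S,11R)-9-acetyloxy-4-methyl-12-methylidene-10-(2-methylprop-2-enoyloxy)-13-oxo-3,14-dioxatricyclo[9.3.0.0(2,4)]tetradec-7-ene-8-carboxylate (germacrane numbering: 4R,5S,6S,7R,8S,9S) | C=C(C)C(=O)O[C@H]1[C@H]2C(=C)C(=O)O[C@@H]2[C@@H]2O[C@]2(C)CC/C=C(/C(=O)OC)[C@@H]1OC(C)=O | target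

**Totals**
Total step count: 19. Longest linear sequence: 18 (steps 1–6 and 8–19, from nerol).

**Steps most likely to fail, with fallbacks**

Step 18 (ring closure). What may go wrong: intermolecular addition (oligomerisation) in place of ring closure; reductive loss of the α-acetoxy group by divalent chromium; chloride opening of the oxirane by the Lewis-acidic chromium salts; lactonisation of the new C8 alkoxide onto the C14 ester; or closure with the opposite sense at C8. The fallback sets out from 21 and returns at 25, and replaces the reductive metal-mediated closure by a thermal allylboration. Bromide 21 would be borylated (B2pin2, Pd2(dba)3 cat., DMSO, rt) to the allylboronate F1. DDQ would then give the alcohol F2 and Dess–Martin oxidation the boronate aldehyde F3. Heating F3 at high dilution in toluene should close the ring through the same chair transition state to the cyclic borate F4 (not isolated), and mild aqueous hydrolysis would give 25. Should either closure deliver the 8S alcohol instead, it would simply be acylated with retention (it is compound F6 of the next fallback).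

Step 19 (Mitsunobu inversion). What may go wrong: no displacement at the hindered ring carbon; elimination towards C7; or participation of the neighbouring C9 acetate (acetoxonium ion), leading to retention or acyl scrambling. The fallback sets out from 25 and returns at 26, and inverts C8 by oxidation and reduction. Dess–Martin oxidation of 25 would give the C8 ketone F5. Reduction with NaBH4/CeCl3 in MeOH at −78 °C, with hydride arriving anti to the C9 acetate (Felkin–Anh) and the cold cerium conditions sparing the α-methylene lactone, should give the 8S alcohol F6. Acylation of F6 with methacrylic anhydride, Et3N and DMAP would give 26.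

Step 15 (metathesis). What may go wrong: catalyst deactivation by the allylic bromide, or failure of the hindered bromomethyl acrylate to engage, so that the vinyl group dimerises instead. The fallback sets out from 19 and returns at 21, and introduces the bromide only after the ring is closed. Alcohol 19 would be esterified (DIC, DMAP cat.) with 2-{[(tert-butyldimethylsilyl)oxy]methyl}acrylic acid to the silyloxymethyl acrylate F7. Metathesis under the conditions of step 15 would give the silyloxymethyl butenolide F8. Bu4NF/AcOH would free the hydroxymethyl butenolide F9, and Appel bromination (CBr4, PPh3, CH2Cl2, 0 °C) would give 21.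

Further compounds
F1 | step 18 | methyl (2E)-2-{(1S)-1-acetoxy-2-[(4-methoxybenzyl)oxy]ethyl}-5-[(2R,3S)-2-methyl-3-{(2S)-5-oxo-4-[(4,4,5,5-tetramethyl-1,3,2-dioxaborolan-2-yl)methyl]-2,5-dihydrofuran-2-yl}oxiran-2-yl]pent-2-enoate | COc1ccc(COC[C@@H](OC(C)=O)/C(C(=O)OC)=C\CC[C@@]2(C)O[C@H]2[C@H]2OC(=O)C(CB3OC(C)(C)C(C)(C)O3)=C2)cc1
F2 | step 18 | C8 primary alcohol corresponding to F1 (p-methoxybenzyl group removed) | OC[C@@H](OC(C)=O)/C(C(=O)OC)=C\CC[C@@]1(C)O[C@H]1[C@H]1OC(=O)C(CB2OC(C)(C)C(C)(C)O2)=C1
F3 | step 18 | C8 aldehyde corresponding to F2 | O=C[C@@H](OC(C)=O)/C(C(=O)OC)=C\CC[C@@]1(C)O[C@H]1[C@H]1OC(=O)C(CB2OC(C)(C)C(C)(C)O2)=C1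
F4 | step 18 | pinacol borate ester of 25 (boron on the C8 oxygen) | CC1(C)OB(O[C@@H]2[C@H]3C(=C)C(=O)O[C@@H]3[C@@H]3O[C@]3(C)CC/C=C(/C(=O)OC)[C@@H]2OC(C)=O)OC1(C)C
F5 | step 19 | C8 ketone of 25, methyl (1S,2S,4R,7E,9S,11S)-9-acetyloxy-4-methyl-12-methylidene-10,13-dioxo-3,14-dioxatricyclo[9.3.0.0(2,4)]tetradec-7-ene-8-carboxylate | O=C1[C@H]2C(=C)C(=O)O[C@@H]2[C@@H]2O[C@]2(C)CC/C=C(/C(=O)OC)[C@@H]1OC(C)=O
F6 | step 19 | 8S alcohol, the C8 epimer of 25 (10S in the tricyclic name) | O[C@H]1[C@H]2C(=C)C(=O)O[C@@H]2[C@@H]2O[C@]2(C)CC/C=C(/C(=O)OC)[C@@H]1OC(C)=O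
F7 | step 15 | 2-{[(tert-butyldimethylsilyl)oxy]methyl}acrylate ester of 19 | COc1ccc(COC[C@@H](OC(C)=O)/C(C(=O)OC)=C\CC[C@@]2(C)O[C@H]2[C@@H](OC(=O)C(=C)CO[Si](C)(C)C(C)(C)C)C=C)cc1
F8 | step 15 | butenolide of 21 carrying CH2OSi(t-Bu)Me2 in place of CH2Br | COc1ccc(COC[C@@H](OC(C)=O)/C(C(=O)OC)=C\CC[C@@]2(C)O[C@H]2[C@H]2OC(=O)C(CO[Si](C)(C)C(C)(C)C)=C2)cc1
F9 | step 15 | butenolide of 21 carrying CH2OH in place of CH2Br | COc1ccc(COC[C@@H](OC(C)=O)/C(C(=O)OC)=C\CC[C@@]2(C)O[C@H]2[C@H]2OC(=O)C(CO)=C2)cc1
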